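## The problem

The target joins two terpenoid ring systems through a four-carbon chain. The left half is a trans-fused 2,2-dimethyloxepane–cyclohexane, numbered here as a decahydro-1-benzoxepine: O1, C2 gem-dimethyl, C5a angular methyl, C6 tertiary carbinol carrying the chain, C7 secondary methyl, C9a ring-fusion CH–O. The right half is a bicyclo[2.2.2]octane: C1 bridgehead CH, C2 quaternary carbon with methyl and the chain, C3 CH2, C4 bridgehead tertiary alcohol, C5 CH with the arylmethyl group, C6 gem-dimethyl, C7–C8 ethano bridge. The arene is a hydroquinone sulfated on the oxygen meta to the benzylic carbon.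

The eight stereocentres form two clusters of four, separated by four methylene groups. Neither half can control the other, so each must be made as a single enantiomer and the two joined.

In the bicycle, C1 and C4 are tied to C2 by the ring. The real questions are the orientation at C2 (chain toward the C5–C6 bridge) and at C5 (hydrogen toward the C2–C3 bridge); a functional group on C2 is well placed to deliver hydrogen to C5.

In the benzoxepane, the quaternary C5a controls the rest: the trans fusion at C9a, the equatorial methyl at C7, and at C6 an axial hydroxyl with the chain on the face of the axial angular methyl. That is the hindered face, so adding a carbon nucleophile to a C6 ketone should give the wrong epimer.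

The fragile functions are the aryl sulfate (acid-labile, needed on one specific oxygen), the free hydroquinone (easily oxidised), the two tertiary alcohols (the C5 cation of the bicycle rearranges, the C6 carbinol dehydrates) and the tertiary ether of the oxepane.

The feature that opens the key step is the C2–C3 bridge. It is a methacrylate unit, with its CH2 on the oxygenated bridgehead C4 and its substituted carbon on the bridgehead CH C1. The other six carbons (C4, C5, C6, C1, C7, C8) are a cyclohexenone whose α'-carbon bears the oxygen. The enolate of a 6-alkoxycyclohex-2-enone is nucleophilic at that carbon and the methacrylate is electrophilic at its CH2, so a Michael–Michael annulation gives this bridge orientation. A Diels–Alder addition to a 1-oxygenated cyclohexadiene would give the opposite one.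

## Retrosynthesis

**Sulfate and protecting groups (47 ⇐ 46 ⇐ 45 ⇐ 44).** The S–O bond, the two O–benzyl bonds and the two C–H bonds of the saturated chain are cut first. The sulfate is the most fragile group, so it goes on in the penultimate step, onto the single free phenol of 45. The other phenol and the bridgehead alcohol stay as benzyl ethers, because neutral hydrogenolysis spares an aryl sulfate salt and saturates the chain alkene in the same operation. Sulfating a free hydroquinone instead would need regioselection on an air-sensitive compound. The forward route therefore needs one phenol protecting group (methoxymethyl in 44) that leaves without hydrogen or strong acid.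

**The chain (44 ⇐ 28 + 43).** The C=C bond between the third and fourth chain carbons, counted from C6 of the benzoxepane, is cut to two terminal alkenes. A cut at the carbinol would mean adding the chain to a C6 ketone from the hindered face. A cut at the quaternary C2 of the bicycle would need a neopentyl substitution. The chosen cut gives two halves of similar size with four stereocentres each, and asks only for a cross-metathesis in which the hindered vinyl group of 28 does not homodimerise.

**The tertiary carbinol (43 ⇐ 42 ⇐ 41 ⇐ 40).** The bond between the first and second chain carbons is cut (epoxide CH2 plus an allyl nucleophile), then the epoxide C–O bond, then the exocyclic C=C back to ketone 40. Oxygen is thus delivered to the alkene anti to the axial angular methyl, which gives the axial C6–O bond; the chain then grows from the equatorial CH2. The forward steps need face selectivity in the epoxidation and substitution at the CH2 only.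

**Methyl group and oxidation level (40 ⇐ 38 ⇐ 37 ⇐ 36).** The C7–CH3 bond is cut to the enolate of 38, whose only enolisable position is C7; equilibration puts the methyl equatorial. The ketone is traced to acetate 36, because C6 must be masked while the oxepane closes.

**The oxepane (36 ⇐ 35 ⇐ 32 + 33).** The tertiary O1–C2 bond and the C3–C4 bond are cut. Cutting C9a–O instead would need substitution at a neopentyl secondary carbon, or reduction of a bicyclic oxocarbenium ion of uncertain face. The tertiary centre ionises easily and the hydroxyl is already fixed trans to the side chain. The precursors are a monocyclic allyl compound 32 and the commodity alkene 33.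

**The cyclohexane stereocentres (32 ⇐ 31 ⇐ 30 ⇐ 29).** The C–H bond at the free carbinol, the C–H bond at the acylated carbinol and the C–allyl bond are cut. Desymmetrising reduction of the prochiral dione 30 fixes the quaternary centre. The first hydroxyl then directs the second reduction to the anti diol and is acylated in the same step, so the two oxygens are set and told apart in two operations.

**Vinyl group and C5 (28 ⇐ 27 ⇐ 26 ⇐ 25).** The vinyl carbon is removed back to aldehyde 27 and alcohol 26, then the C5–H bond back to styrene 25. The ester carbon is held at the alcohol level until then, because the hydroxymethyl group on C2 is the only handle on the face of the alkene where hydrogen must arrive; undirected hydrogenation would use the open face.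

**The arylmethyl group (25 ⇐ 24 ⇐ 23 ⇐ 16 + 21; 21 ⇐ 20 ⇐ 19 ⇐ 18 ⇐ 17).** The C5=C bond is traced to a tertiary alcohol and the C5–CH2Ar bond to ketone 16 and benzylic chloride 21. The annulation leaves its ketone at C5, and the arene comes from a cheap aldehyde 17 whose two phenols differ in reactivity. Hydroboration and cross-coupling of an exocyclic methylene would put hydrogen on the open face of C5 and give the wrong epimer.

**The gem-dimethyl group (16 ⇐ 12).** Two C6–CH3 bonds are cut. C6 is the only enolisable carbon of 12, so no selectivity question arises.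

**Key disconnection (12 ⇐ 9 + 3).** The C3–C4 and C1–C2 bonds are cut. The bicycle, with three stereocentres and one ring, falls to a racemic enone and a methacrylate. The forward step needs C-selective conjugate addition, endo closure, and a handle for the absolute configuration, which the menthyl ester supplies.

**Starting materials (9 ⇐ 8 ⇐ 6 ⇐ 4; 3 ⇐ 1 + 2).** The C6–O bond of the enone is made by α'-oxidation of cyclohexenone 4 through its silyl dienol ether. The chiral ester is an acylation of menthol 1 with 2.

## Roads not taken

**Alternative 1:** This road cuts the C5a–C6 bond of the left cyclohexane on the otherwise complete skeleton. An iron hydride (Fe(acac)3, PhSiH3) transfers a hydrogen atom to the trisubstituted alkene of the seco keto oxepene A2. The tertiary radical adds 6-exo to the chain ketone and gives the protected skeleton A1.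
- Merits: it forms the most congested bond of the left half, between a quaternary carbon and a tertiary carbinol, in one step. It needs no exocyclic alkene, epoxide or cuprate, so it is about three steps shorter than steps 25–27 here, and it is more convergent.
- Weak points: radical addition to a ketone is reversible and depends on fast reduction of the alkoxy radical. One late step must set C5a and C6 relative to C9a and to an epimerisable C7, with no element that clearly enforces the trans fusion and the axial hydroxyl. The oxepene needs a tertiary alkyl ether of a secondary allylic alcohol.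
- Comparison: it does not address the bicyclo[2.2.2]octane, which still needs its own construction. It places its least predictable step at the end, on the most valuable material; the chosen plan is longer on the left but sets each centre by a separately arguable step and takes its main risk in step 5, on commodity materials.

**Alternative 2:** This road cuts the C4–CH2 bond of the ethano bridge. Under KOH in methanol the acetyl methyl of the 4-acetylcyclohexanone A4 adds to the ring ketone and gives the bridgehead ketol A3.
- Merits: the bridgehead alcohol appears free, and the gem-dimethyl and arylmethyl groups are in place before the ring closes. The hindered ketone addition and the directed hydrogenation of the chosen plan are avoided, and the C5 centre, α to the ring ketone, can settle by equilibration. In these respects it is better.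
- Weak points: the aldol is reversible and closes a strained ketol through a boat with the acetyl group axial. A4 carries four contiguous substituted carbons that must be assembled with control beforehand. The ketone left in the ethano bridge must be removed, and basic deoxygenation invites retro-aldol opening.
- Comparison: the chosen plan builds the whole bicyclic skeleton with its quaternary centre from two simple partners in one step, with the ketone exactly where the arylmethyl group goes and no extra function to excise.

**Alternative 3:** This road cuts the C4–C5 bond. SmI2 with HMPA and tert-butanol turns the styrenyl cyclohexanone A6 into its ketyl, which adds 6-exo to the styrene carbon next to the gem-dimethyl group and gives the bicyclooctanol A5.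
- Merits: the bridgehead carbinol and the C5 stereocentre form together, the arene arrives with the alkene, and the alcohol needs no protection. The dimethylation, Grignard addition, dehydration and directed hydrogenation used here (steps 6, 11, 12, 14) are not needed. That is about four steps saved after ring closure, a real advantage.
- Weak points: A6 needs the quaternary centre and its neighbour, with a bulky 1,1-dimethylallyl group, set by separate chemistry. The closure requires that group axial and a boat transition state. The C5 configuration depends on how the styrene lies over the ring, which is hard to predict. HMPA is required.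
- Comparison: the chosen plan has a polar annulation whose regiochemistry is fixed by mechanism, an endo closure that sets the quaternary centre in the ring-forming step, and a C5 centre set by a director whose geometry can be checked on models.

Key step: step 5

Assumption: from step 30 on the aryl sulfate would be handled as its sodium salt; 46 and 47 are listed as the free hydrogen sulfates, the form in which the target is drawn.

Remark: locants in the names follow the numbering used in the first section.

## Route

Step 1
Reactants: 1 (1R,2S,5R)-(–)-menthol; 2 methacryloyl chloride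
Product: 3 (1R,2S,5R)-menthyl methacrylate
Conditions: Et3N, DMAP (cat.), CH2Cl2, 0 °C → rt
Reagents that add atoms: none
Why: Acylation of a secondary alcohol by an acid chloride (nucleophilic acyl substitution); no stereocentre is touched, and the bulky chiral ester later serves as resolving handle and shields the ester carbonyl.

Step 2
Reactants: 4 cyclohex-2-en-1-one
Product: 6 2-(trimethylsilyloxy)cyclohexa-1,3-diene, via lithium dienolate 5 (not isolated)
Conditions: LiN(iPr)2, THF, −78 °C; Me3SiCl, −78 °C → rt
Reagents that add atoms: chlorotrimethylsilane, C[Si](C)(C)Cl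
Why: Kinetic deprotonation of the enone at C6 gives the cross-conjugated dienolate, which is silylated on oxygen (silyl enol ether formation).

Step 3
Reactants: 6 2-(trimethylsilyloxy)cyclohexa-1,3-diene
Product: 8 6-hydroxycyclohex-2-en-1-one (racemic), via 6-(trimethylsilyloxy)cyclohex-2-en-1-one 7 (not isolated)
Conditions: mCPBA, NaHCO3, CH2Cl2, −20 → 0 °C; then HCl (1 M), THF, 0 °C
Reagents that add atoms: 3-chloroperoxybenzoic acid, OOC(=O)c1cccc(Cl)c1
Why: Rubottom oxidation: the electron-rich silyl enol ether double bond is epoxidised in preference to the disubstituted alkene, the silyloxy epoxide rearranges to the α-silyloxy ketone and acid removes silicon. The new centre is racemic and is erased in step 5.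

Step 4
Reactants: 8 6-hydroxycyclohex-2-en-1-one
Product: 9 6-(benzyloxy)cyclohex-2-en-1-one (racemic)
Conditions: benzyl 2,2,2-trichloroacetimidate, TfOH (cat.), CH2Cl2/cyclohexane, 0 °C → rt
Reagents that add atoms: benzyl 2,2,2-trichloroacetimidate, N=C(OCc1ccccc1)C(Cl)(Cl)Cl
Why: Acid-catalysed O-benzylation with an imidate; base is avoided because the α-hydroxy enone would tautomerise to the diosphenol.

Step 5
Reactants: 9 6-(benzyloxy)cyclohex-2-en-1-one; 3 (1R,2S,5R)-menthyl methacrylate
Product: 12 (1R,2S,5R)-menthyl (1R,2R,4S)-4-(benzyloxy)-2-methyl-5-oxobicyclo[2.2.2]octane-2-carboxylate, via lithium dienolate 10 (not isolated), via ester enolate adduct 11 (not isolated)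
Conditions: LiN(iPr)2 (1.05 equiv), THF, −78 °C; then 3, −78 → −20 °C; NH4Cl (aq.); chromatography and crystallisation of the diastereomers
Reagents that add atoms: none
Why: LiN(iPr)2 removes the C6 proton of 9 under kinetic control to give the cross-conjugated dienolate 10, whose oxygen-bearing carbon adds to the CH2 terminus of 3; the ester enolate 11 then adds to the enone β-carbon and the resulting ketone enolate is protonated on work-up. The closest known reaction type is the lithium dienolate double Michael annulation of cyclohex-2-enones with acrylates and methacrylates to bicyclo[2.2.2]octan-2-ones. The new six-membered ring is closed 6-exo-trig by the ester enolate; the two-atom tether can only reach the enone carbon on the face that already carries the CH2 group, which fixes the two bridgeheads relative to each other. The quaternary centre C2 is set in this closure by the endo-type arrangement in which lithium bridges the ester enolate oxygen and the enone oxygen, so the ester ends syn to the ketone bridge and the methyl group toward the ethano bridge. The enone is achiral once enolised, so both absolute senses form; the menthyl group turns them into diastereomers, and the (1R,2R,4S) isomer 12 is the one kept. The step needs conjugate rather than carbonyl addition and C- rather than O-alkylation, which the soft, fully substituted enolate carbon and the hindered menthyl ester carbonyl favour; the regiochemistry (CH2 next to the oxygenated bridgehead) follows from the polar stepwise mechanism. The bulky ester also slows anionic oligomerisation of the methacrylate.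

Step 6
Reactants: 12 (1R,2S,5R)-menthyl (1R,2R,4S)-4-(benzyloxy)-2-methyl-5-oxobicyclo[2.2.2]octane-2-carboxylate
Product: 16 (1R,2S,5R)-menthyl (1R,2R,4S)-4-(benzyloxy)-2,6,6-trimethyl-5-oxobicyclo[2.2.2]octane-2-carboxylate, via lithium enolate 13 (not isolated), via 6-monomethyl ketone 14 (not isolated), via lithium enolate 15 (not isolated)
Conditions: LiN(iPr)2, THF, −78 °C; MeI, −78 → 0 °C; then LiN(iPr)2, DMPU, −78 °C; MeI, −78 → 0 °C (one flask)
Reagents that add atoms: iodomethane, CI
Why: Enolate C-alkylation, twice; C6 is the only enolisable position (the other α-carbon is the bridgehead C–OBn, the ester α-carbon is quaternary). Lithium enolates at low temperature should not open by retro-Michael reaction, and the transient C6 centre disappears with the second methyl group.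

Step 7
Reactants: 17 2,5-dihydroxybenzaldehyde
Product: 18 2-hydroxy-5-(methoxymethoxy)benzaldehyde
Conditions: MOMCl (1.05 equiv), iPr2NEt, CH2Cl2, 0 °C
Reagents that add atoms: chloromethyl methyl ether, COCCl
Why: O-alkylation of the phenol that is not hydrogen-bonded to the aldehyde; the chelated 2-OH is much less nucleophilic under amine base.

Step 8
Reactants: 18 2-hydroxy-5-(methoxymethoxy)benzaldehyde
Product: 19 2-(benzyloxy)-5-(methoxymethoxy)benzaldehyde
Conditions: BnBr, K2CO3, DMF, rt
Reagents that add atoms: benzyl bromide, BrCc1ccccc1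
Why: Williamson etherification of the remaining phenol.

Step 9
Reactants: 19 2-(benzyloxy)-5-(methoxymethoxy)benzaldehyde
Product: 20 [2-(benzyloxy)-5-(methoxymethoxy)phenyl]methanol
Conditions: NaBH4, MeOH, 0 °C
Reagents that add atoms: none
Why: Borohydride reduction of an aryl aldehyde to the benzylic alcohol.

Step 10
Reactants: 20 [2-(benzyloxy)-5-(methoxymethoxy)phenyl]methanol
Product: 21 1-(benzyloxy)-2-(chloromethyl)-4-(methoxymethoxy)benzene
Conditions: PPh3, N-chlorosuccinimide, CH2Cl2, 0 °C
Reagents that add atoms: N-chlorosuccinimide, ClN1C(=O)CCC1=O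
Why: Appel-type chlorination under neutral conditions, which the acid-labile methoxymethyl ether tolerates.

Step 11
Reactants: 16 (1R,2S,5R)-menthyl (1R,2R,4S)-4-(benzyloxy)-2,6,6-trimethyl-5-oxobicyclo[2.2.2]octane-2-carboxylate; 21 1-(benzyloxy)-2-(chloromethyl)-4-(methoxymethoxy)benzene
Product: 23 (1R,2S,5R)-menthyl (1R,2R,4S,5R)-4-(benzyloxy)-5-[2-(benzyloxy)-5-(methoxymethoxy)benzyl]-5-hydroxy-2,6,6-trimethylbicyclo[2.2.2]octane-2-carboxylate, via benzylic Grignard reagent 22 (not isolated)
Conditions: 21, Mg, THF, 0 °C; then 16, LaCl3·2LiCl (0.3 equiv), THF, −78 → 0 °C; NH4Cl (aq.)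
Reagents that add atoms: none
Why: Grignard 1,2-addition to a non-enolisable ketone; benzylic magnesium reagents add to hindered ketones and cannot reduce them (no β-hydrogen), and the neopentyl menthyl ester should be left alone at or below 0 °C. Attack is expected from the ethano-bridge face, but the new carbinol centre is removed in step 12.

Step 12
Reactants: 23 (1R,2S,5R)-menthyl (1R,2R,4S,5R)-4-(benzyloxy)-5-[2-(benzyloxy)-5-(methoxymethoxy)benzyl]-5-hydroxy-2,6,6-trimethylbicyclo[2.2.2]octane-2-carboxylate
Product: 24 (1R,2S,5R)-menthyl (1R,2R,4S,5Z)-4-(benzyloxy)-5-[2-(benzyloxy)-5-(methoxymethoxy)benzylidene]-2,6,6-trimethylbicyclo[2.2.2]octane-2-carboxylate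
Conditions: Martin sulfurane Ph2S[OC(CF3)2Ph]2, CH2Cl2, 0 °C → rt
Reagents that add atoms: none
Why: Dehydration of a tertiary alcohol through its alkoxysulfurane; only the benzylic hydrogens are β to the carbinol carbon, so one conjugated regioisomer should form, and the fast low-temperature elimination limits Wagner–Meerwein shifts of a bicyclooctyl cation. The Z isomer (aryl away from the gem-dimethyl group) is expected; either geometry serves step 14.

Step 13
Reactants: 24 (1R,2S,5R)-menthyl (1R,2R,4S,5Z)-4-(benzyloxy)-5-[2-(benzyloxy)-5-(methoxymethoxy)benzylidene]-2,6,6-trimethylbicyclo[2.2.2]octane-2-carboxylate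
Product: 25 [(1R,2R,4S,5Z)-4-(benzyloxy)-5-[2-(benzyloxy)-5-(methoxymethoxy)benzylidene]-2,6,6-trimethylbicyclo[2.2.2]octan-2-yl]methanol
Conditions: LiAlH4, THF, 0 → 60 °C
Reagents that add atoms: none
Why: Hydride reduction of the hindered ester to the primary alcohol with release of menthol; ethers, acetal and styrene are inert.

Step 14
Reactants: 25 [(1R,2R,4S,5Z)-4-(benzyloxy)-5-[2-(benzyloxy)-5-(methoxymethoxy)benzylidene]-2,6,6-trimethylbicyclo[2.2.2]octan-2-yl]methanol
Product: 26 [(1R,2R,4S,5S)-4-(benzyloxy)-5-[2-(benzyloxy)-5-(methoxymethoxy)benzyl]-2,6,6-trimethylbicyclo[2.2.2]octan-2-yl]methanol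
Conditions: [Ir(cod)(PCy3)(py)]PF6 (10 mol %), H2 (1 atm), CH2Cl2, rt
Reagents that add atoms: none
Why: Hydroxyl-directed homogeneous hydrogenation with Crabtree's catalyst. The hydroxymethyl group on C2 reaches the face of the C5 alkene that looks toward the C2–C3 bridge, binds iridium and delivers hydrogen there, so the C5 hydrogen ends syn to that bridge and the arylmethyl group points to the ethano bridge (5S). The cationic iridium catalyst does not cleave benzyl ethers.

Step 15
Reactants: 26 [(1R,2R,4S,5S)-4-(benzyloxy)-5-[2-(benzyloxy)-5-(methoxymethoxy)benzyl]-2,6,6-trimethylbicyclo[2.2.2]octan-2-yl]methanol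
Product: 27 (1R,2R,4S,5S)-4-(benzyloxy)-5-[2-(benzyloxy)-5-(methoxymethoxy)benzyl]-2,6,6-trimethylbicyclo[2.2.2]octane-2-carbaldehyde
Conditions: Dess–Martin periodinane, NaHCO3, CH2Cl2, rt
Reagents that add atoms: none
Why: Dess–Martin oxidation of a neopentyl primary alcohol to a non-enolisable aldehyde.

Step 16
Reactants: 27 (1R,2R,4S,5S)-4-(benzyloxy)-5-[2-(benzyloxy)-5-(methoxymethoxy)benzyl]-2,6,6-trimethylbicyclo[2.2.2]octane-2-carbaldehyde
Product: 28 (1R,2S,4S,5S)-4-(benzyloxy)-5-[2-(benzyloxy)-5-(methoxymethoxy)benzyl]-2-ethenyl-2,6,6-trimethylbicyclo[2.2.2]octane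
Conditions: Ph3PCH3Br, KOtBu, THF, 0 °C → rt
Reagents that add atoms: methyltriphenylphosphonium bromide, C[P+](c1ccccc1)(c1ccccc1)c1ccccc1.[Br-]
Why: Wittig methylenation; the aldehyde has no α-hydrogen, so it can neither enolise nor epimerise.

Step 17
Reactants: 29 2-methylcyclohexane-1,3-dione
Product: 30 2-methyl-2-(prop-2-en-1-yl)cyclohexane-1,3-dione
Conditions: allyl acetate, Pd(PPh3)4 (2 mol %), DBU, toluene, rt
Reagents that add atoms: allyl acetate, C=CCOC(C)=O
Why: Tsuji–Trost allylation; the soft dione enolate is alkylated on carbon by the π-allyl palladium complex.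

Step 18
Reactants: 30 2-methyl-2-(prop-2-en-1-yl)cyclohexane-1,3-dione
Product: 31 (2S,3S)-3-hydroxy-2-methyl-2-(prop-2-en-1-yl)cyclohexan-1-one (hydroxyl cis to allyl)
Conditions: baker's yeast (Saccharomyces cerevisiae), sucrose, H2O, 30 °C
Reagents that add atoms: none
Why: Enantiotopic-group-selective carbonyl reduction; yeast reduces 2,2-disubstituted cyclohexane-1,3-diones of this kind to the (S)-alcohol with hydride delivered anti to the larger substituent. This fixes the quaternary carbon that becomes C5a.

Step 19
Reactants: 31 (2S,3S)-3-hydroxy-2-methyl-2-(prop-2-en-1-yl)cyclohexan-1-one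
Product: 32 (1S,2R,3S)-3-hydroxy-2-methyl-2-(prop-2-en-1-yl)cyclohexyl acetate
Conditions: SmI2 (0.3 equiv), MeCHO (6 equiv), THF, −10 °C
Reagents that add atoms: acetaldehyde, CC=O
Why: Evans–Tishchenko reduction: the samarium-bound hemiacetal formed from the hydroxyl and acetaldehyde delivers hydride to the ketone on the face of the existing oxygen. The anti diol results, with the old hydroxyl acetylated and the new one (trans to the allyl group) free, so stereocontrol and differentiation come in one step.

Step 20
Reactants: 32 (1S,2R,3S)-3-hydroxy-2-methyl-2-(prop-2-en-1-yl)cyclohexyl acetate; 33 2-methylbut-3-en-2-ol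
Product: 35 (1S,2R,3S)-3-hydroxy-2-(4-hydroxy-4-methylpentyl)-2-methylcyclohexyl acetate, via E-alkene 34 (not isolated)
Conditions: second-generation Grubbs catalyst RuCl2(=CHPh)(H2IMes)(PCy3) (3 mol %), 33 (5 equiv), CH2Cl2, 40 °C; then Pt/C, H2 (1 atm), EtOAc, rt (same flask)
Reagents that add atoms: none
Why: Olefin cross-metathesis of a monosubstituted alkene with a tertiary allylic alcohol, a partner that homodimerises slowly and gives E products, then heterogeneous hydrogenation of 34.

Step 21
Reactants: 35 (1S,2R,3S)-3-hydroxy-2-(4-hydroxy-4-methylpentyl)-2-methylcyclohexyl acetate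
Product: 36 (5aR,6S,9aS)-2,2,5a-trimethyldecahydro-1-benzoxepin-6-yl acetate
Conditions: Bi(OTf)3 (5 mol %), CH2Cl2 (0.02 M), 0 °C → rt
Reagents that add atoms: none
Why: Acid-catalysed dehydrative etherification: the tertiary alcohol ionises and the cation is captured by the secondary hydroxyl on the neighbouring carbon, which lies trans-diequatorial to the chain, closing the oxepane. The acetate blocks the other oxygen, and the trans ring fusion is the one set in step 19.

Step 22
Reactants: 36 (5aR,6S,9aS)-2,2,5a-trimethyldecahydro-1-benzoxepin-6-yl acetate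
Product: 37 (5aS,6S,9aS)-2,2,5a-trimethyldecahydro-1-benzoxepin-6-ol
Conditions: K2CO3, MeOH, 40 °C
Reagents that add atoms: none
Why: Methanolysis of the acetate (transesterification).

Step 23
Reactants: 37 (5aS,6S,9aS)-2,2,5a-trimethyldecahydro-1-benzoxepin-6-ol
Product: 38 (5aR,9aS)-2,2,5a-trimethyloctahydro-1-benzoxepin-6(2H)-one
Conditions: Dess–Martin periodinane, NaHCO3, CH2Cl2, rt
Reagents that add atoms: none
Why: Dess–Martin oxidation of the secondary alcohol to the ketone.

Step 24
Reactants: 38 (5aR,9aS)-2,2,5a-trimethyloctahydro-1-benzoxepin-6(2H)-one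
Product: 40 (5aR,7S,9aS)-2,2,5a,7-tetramethyloctahydro-1-benzoxepin-6(2H)-one, via lithium enolate 39 (not isolated)
Conditions: LiN(iPr)2, THF, −78 °C; MeI, −78 → 0 °C; then NaOMe (cat.), MeOH, rt
Reagents that add atoms: iodomethane, CI
Why: Enolate methylation at C7, the only enolisable position; methoxide equilibration leaves the methyl equatorial (7S), which avoids a 1,3-diaxial contact with the axial angular methyl.

Step 25
Reactants: 40 (5aR,7S,9aS)-2,2,5a,7-tetramethyloctahydro-1-benzoxepin-6(2H)-one
Product: 41 (5aS,7S,9aS)-2,2,5a,7-tetramethyl-6-methylidenedecahydro-1-benzoxepine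
Conditions: Ph3PCH3Br, KOtBu, toluene, 90 °C
Reagents that add atoms: methyltriphenylphosphonium bromide, C[P+](c1ccccc1)(c1ccccc1)c1ccccc1.[Br-]
Why: Wittig methylenation of a hindered ketone under forcing conditions; C7 is epimerisable but already in its thermodynamic configuration.

Step 26
Reactants: 41 (5aS,7S,9aS)-2,2,5a,7-tetramethyl-6-methylidenedecahydro-1-benzoxepine
Product: 42 spiro-epoxide of 41 at C6 (epoxide oxygen axial, trans to the angular methyl)
Conditions: mCPBA, NaHCO3, CH2Cl2, 0 °C
Reagents that add atoms: 3-chloroperoxybenzoic acid, OOC(=O)c1cccc(Cl)c1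
Why: Prilezhaev epoxidation of the exocyclic alkene; the peracid should approach the face opposite the axial methyl on the neighbouring carbon (axial attack), which places the new C6–O bond axial.

Step 27
Reactants: 42 spiro-epoxide
Product: 43 (5aR,6S,7S,9aS)-6-(but-3-en-1-yl)-2,2,5a,7-tetramethyldecahydro-1-benzoxepin-6-ol
Conditions: allylMgBr, CuBr·SMe2 (10 mol %), THF, −30 → 0 °C; NH4Cl (aq.)
Reagents that add atoms: allylmagnesium bromide, C=CC[Mg]Br
Why: Copper-catalysed SN2 opening of the 1,1-disubstituted epoxide at its CH2 carbon; the C6–O bond is untouched, so the configuration from step 26 is kept (axial hydroxyl, equatorial chain).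

Step 28
Reactants: 28 (1R,2S,4S,5S)-4-(benzyloxy)-5-[2-(benzyloxy)-5-(methoxymethoxy)benzyl]-2-ethenyl-2,6,6-trimethylbicyclo[2.2.2]octane; 43 (5aR,6S,7S,9aS)-6-(but-3-en-1-yl)-2,2,5a,7-tetramethyldecahydro-1-benzoxepin-6-ol
Product: 44 E-alkene joining the two halves (stereocentres as in 28 and 43)
Conditions: second-generation Hoveyda–Grubbs catalyst RuCl2(=CH-C6H4-2-OiPr)(H2IMes) (10 mol %), 43 (1.5 equiv), CH2Cl2, 40 °C
Reagents that add atoms: none
Why: Cross-metathesis between a reactive terminal alkene and a vinyl group on a quaternary carbon, a partner that does not homodimerise. The E isomer is expected, and the geometry is irrelevant because the alkene is hydrogenated in step 31.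

Step 29
Reactants: 44 E-alkene joining the two halves
Product: 45 phenol (methoxymethyl group removed)
Conditions: HCl (0.3 M in MeOH), CH2Cl2, 0 °C → rt
Reagents that add atoms: none
Why: Acid-catalysed acetal exchange removes the aryl methoxymethyl ether; the tertiary alcohol, the tertiary ether and the benzyl ethers should be stable to dilute methanolic HCl at room temperature.

Step 30
Reactants: 45 phenol
Product: 46 aryl hydrogen sulfate of 45
Conditions: SO3·pyridine, pyridine, rt; NaHCO3 (aq.)
Reagents that add atoms: sulfur trioxide pyridine complex, O=S(=O)([O-])[n+]1ccccc1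
Why: O-sulfation of the phenol; the hindered tertiary alcohol does not react under these conditions.

Step 31
Reactants: 46 aryl hydrogen sulfate
Product: 47 CNP0255133.1
Conditions: H2 (1 atm), Pd(OH)2/C, MeOH/EtOAc, rt (sodium salt); acidic ion-exchange resin, 0 °C
Reagents that add atoms: none
Why: One operation hydrogenates the chain alkene and hydrogenolyses the aryl and the bridgehead benzyl ethers; aryl sulfate monoester salts are stable to neutral hydrogenolysis.

## Compound list

1 | (1R,2S,5R)-(–)-menthol | CC(C)[C@@H]1CC[C@@H](C)C[C@H]1O | starting material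
2 | methacryloyl chloride | C=C(C)C(=O)Cl | starting material
3 | (1R,2S,5R)-menthyl methacrylate | CC(C)[C@@H]1CC[C@@H](C)C[C@H]1OC(=O)C(C)=C | intermediate
4 | cyclohex-2-en-1-one | O=C1C=CCCC1 | starting material
5 | lithium cyclohexa-1,5-dien-1-olate | [Li]OC1=CCCC=C1 | intermediate (not isolated)
6 | 2-(trimethylsilyloxy)cyclohexa-1,3-diene | C[Si](C)(C)OC1=CCCC=C1 | intermediate
7 | 6-(trimethylsilyloxy)cyclohex-2-en-1-one (racemic) | C[Si](C)(C)OC1CCC=CC1=O | intermediate (not isolated)
8 | 6-hydroxycyclohex-2-en-1-one (racemic) | O=C1C=CCCC1O | intermediate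
9 | 6-(benzyloxy)cyclohex-2-en-1-one (racemic) | O=C1C=CCCC1OCc1ccccc1 | intermediate
10 | lithium 6-(benzyloxy)cyclohexa-1,5-dien-1-olate | [Li]OC1=C(OCc2ccccc2)CCC=C1 | intermediate (not isolated)
11 | lithium enolate of menthyl 3-[(1S)-1-(benzyloxy)-2-oxocyclohex-3-en-1-yl]-2-methylpropanoate | CC(C)[C@@H]1CC[C@@H](C)C[C@H]1OC(O[Li])=C(C)C[C@@]2(OCc3ccccc3)CCC=CC2=O | intermediate (not isolated)
12 | (1R,2S,5R)-menthyl (1R,2R,4S)-4-(benzyloxy)-2-methyl-5-oxobicyclo[2.2.2]octane-2-carboxylate | CC(C)[C@@H]1CC[C@@H](C)C[C@H]1OC(=O)[C@]2(C)C[C@@]3(OCc4ccccc4)CC[C@@H]2CC3=O | intermediate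
13 | lithium enolate of 12 | CC(C)[C@@H]1CC[C@@H](C)C[C@H]1OC(=O)[C@]2(C)C[C@@]3(OCc4ccccc4)CC[C@@H]2C=C3O[Li] | intermediate (not isolated)
14 | 6-monomethyl ketone (methyl toward the ethano bridge expected) | CC(C)[C@@H]1CC[C@@H](C)C[C@H]1OC(=O)[C@]2(C)C[C@@]3(OCc4ccccc4)CC[C@@H]2[C@H](C)C3=O | intermediate (not isolated)
15 | lithium enolate of 14 | CC(C)[C@@H]1CC[C@@H](C)C[C@H]1OC(=O)[C@]2(C)C[C@@]3(OCc4ccccc4)CC[C@@H]2C(C)=C3O[Li] | intermediate (not isolated)
16 | (1R,2S,5R)-menthyl (1R,2R,4S)-4-(benzyloxy)-2,6,6-trimethyl-5-oxobicyclo[2.2.2]octane-2-carboxylate | CC(C)[C@@H]1CC[C@@H](C)C[C@H]1OC(=O)[C@]2(C)C[C@@]3(OCc4ccccc4)CC[C@@H]2C(C)(C)C3=O | intermediate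
17 | 2,5-dihydroxybenzaldehyde | O=Cc1cc(O)ccc1O | starting material
18 | 2-hydroxy-5-(methoxymethoxy)benzaldehyde | COCOc1ccc(O)c(C=O)c1 | intermediate
19 | 2-(benzyloxy)-5-(methoxymethoxy)benzaldehyde | COCOc1ccc(OCc2ccccc2)c(C=O)c1 | intermediate
20 | [2-(benzyloxy)-5-(methoxymethoxy)phenyl]methanol | COCOc1ccc(OCc2ccccc2)c(CO)c1 | intermediate
21 | 1-(benzyloxy)-2-(chloromethyl)-4-(methoxymethoxy)benzene | COCOc1ccc(OCc2ccccc2)c(CCl)c1 | intermediate
22 | [2-(benzyloxy)-5-(methoxymethoxy)benzyl]magnesium chloride | COCOc1ccc(OCc2ccccc2)c(C[Mg]Cl)c1 | intermediate (not isolated)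
23 | menthyl (1R,2R,4S,5R)-4-(benzyloxy)-5-[2-(benzyloxy)-5-(methoxymethoxy)benzyl]-5-hydroxy-2,6,6-trimethylbicyclo[2.2.2]octane-2-carboxylate (hydroxyl toward the C2–C3 bridge) | CC(C)[C@@H]1CC[C@@H](C)C[C@H]1OC(=O)[C@]2(C)C[C@@]3(OCc4ccccc4)CC[C@@H]2C(C)(C)[C@]3(O)Cc2cc(OCOC)ccc2OCc2ccccc2 | intermediate
24 | menthyl (1R,2R,4S,5Z)-4-(benzyloxy)-5-[2-(benzyloxy)-5-(methoxymethoxy)benzylidene]-2,6,6-trimethylbicyclo[2.2.2]octane-2-carboxylate | CC(C)[C@@H]1CC[C@@H](C)C[C@H]1OC(=O)[C@]2(C)C[C@@]3(OCc4ccccc4)CC[C@@H]2C(C)(C)/C3=C/c2cc(OCOC)ccc2OCc2ccccc2 | intermediate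
25 | [(1R,2R,4S,5Z)-4-(benzyloxy)-5-[2-(benzyloxy)-5-(methoxymethoxy)benzylidene]-2,6,6-trimethylbicyclo[2.2.2]octan-2-yl]methanol | OC[C@]1(C)C[C@@]2(OCc3ccccc3)CC[C@@H]1C(C)(C)/C2=C/c1cc(OCOC)ccc1OCc1ccccc1 | intermediate
26 | [(1R,2R,4S,5S)-4-(benzyloxy)-5-[2-(benzyloxy)-5-(methoxymethoxy)benzyl]-2,6,6-trimethylbicyclo[2.2.2]octan-2-yl]methanol | OC[C@]1(C)C[C@@]2(OCc3ccccc3)CC[C@@H]1C(C)(C)[C@@H]2Cc1cc(OCOC)ccc1OCc1ccccc1 | intermediate
27 | (1R,2R,4S,5S)-4-(benzyloxy)-5-[2-(benzyloxy)-5-(methoxymethoxy)benzyl]-2,6,6-trimethylbicyclo[2.2.2]octane-2-carbaldehyde | O=C[C@]1(C)C[C@@]2(OCc3ccccc3)CC[C@@H]1C(C)(C)[C@@H]2Cc1cc(OCOC)ccc1OCc1ccccc1 | intermediate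
28 | (1R,2S,4S,5S)-4-(benzyloxy)-5-[2-(benzyloxy)-5-(methoxymethoxy)benzyl]-2-ethenyl-2,6,6-trimethylbicyclo[2.2.2]octane | C=C[C@]1(C)C[C@@]2(OCc3ccccc3)CC[C@@H]1C(C)(C)[C@@H]2Cc1cc(OCOC)ccc1OCc1ccccc1 | intermediate
29 | 2-methylcyclohexane-1,3-dione | CC1C(=O)CCCC1=O | starting material
30 | 2-methyl-2-(prop-2-en-1-yl)cyclohexane-1,3-dione | C=CCC1(C)C(=O)CCCC1=O | intermediate
31 | (2S,3S)-3-hydroxy-2-methyl-2-(prop-2-en-1-yl)cyclohexan-1-one | O=C1CCC[C@H](O)[C@]1(C)CC=C | intermediate
32 | (1S,2R,3S)-3-hydroxy-2-methyl-2-(prop-2-en-1-yl)cyclohexyl acetate | CC(=O)O[C@H]1CCC[C@H](O)[C@@]1(C)CC=C | intermediate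
33 | 2-methylbut-3-en-2-ol | C=CC(C)(C)O | starting material
34 | (1S,2R,3S)-3-hydroxy-2-[(2E)-4-hydroxy-4-methylpent-2-en-1-yl]-2-methylcyclohexyl acetate | CC(=O)O[C@H]1CCC[C@H](O)[C@@]1(C)C/C=C/C(C)(C)O | intermediate (not isolated)
35 | (1S,2R,3S)-3-hydroxy-2-(4-hydroxy-4-methylpentyl)-2-methylcyclohexyl acetate | CC(=O)O[C@H]1CCC[C@H](O)[C@@]1(C)CCCC(C)(C)O | intermediate
36 | (5aR,6S,9aS)-2,2,5a-trimethyldecahydro-1-benzoxepin-6-yl acetate | CC(=O)O[C@H]1CCC[C@@H]2OC(C)(C)CCC[C@@]12C | intermediate
37 | (5aS,6S,9aS)-2,2,5a-trimethyldecahydro-1-benzoxepin-6-ol | O[C@H]1CCC[C@@H]2OC(C)(C)CCC[C@@]12C | intermediate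
38 | (5aR,9aS)-2,2,5a-trimethyloctahydro-1-benzoxepin-6(2H)-one | O=C1CCC[C@@H]2OC(C)(C)CCC[C@@]12C | intermediate
39 | lithium enolate of 38 | [Li]OC1=CCC[C@@H]2OC(C)(C)CCC[C@@]12C | intermediate (not isolated)
40 | (5aR,7S,9aS)-2,2,5a,7-tetramethyloctahydro-1-benzoxepin-6(2H)-one | C[C@H]1CC[C@@H]2OC(C)(C)CCC[C@@]2(C)C1=O | intermediate
41 | (5aS,7S,9aS)-2,2,5a,7-tetramethyl-6-methylidenedecahydro-1-benzoxepine | C[C@H]1CC[C@@H]2OC(C)(C)CCC[C@@]2(C)C1=C | intermediate
42 | spiro-epoxide of 41 at C6 (oxygen axial, trans to the angular methyl, cis to the C7 methyl) | C[C@H]1CC[C@@H]2OC(C)(C)CCC[C@@]2(C)[C@]1(O3)C3 | intermediate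
43 | (5aR,6S,7S,9aS)-6-(but-3-en-1-yl)-2,2,5a,7-tetramethyldecahydro-1-benzoxepin-6-ol | C[C@H]1CC[C@@H]2OC(C)(C)CCC[C@@]2(C)[C@]1(O)CCC=C | intermediate
44 | E-alkene joining 43 and 28: benzoxepan-6-ol linked by a but-3-ene-1,4-diyl chain to C2 of the protected bicyclooctane | C[C@H]1CC[C@@H]2OC(C)(C)CCC[C@@]2(C)[C@]1(O)CC/C=C/[C@]1(C)C[C@@]2(OCc3ccccc3)CC[C@@H]1C(C)(C)[C@@H]2Cc1cc(OCOC)ccc1OCc1ccccc1 | intermediate
45 | phenol from 44 (4-(benzyloxy)-3-substituted phenol) | C[C@H]1CC[C@@H]2OC(C)(C)CCC[C@@]2(C)[C@]1(O)CC/C=C/[C@]1(C)C[C@@]2(OCc3ccccc3)CC[C@@H]1C(C)(C)[C@@H]2Cc1cc(O)ccc1OCc1ccccc1 | intermediate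
46 | aryl hydrogen sulfate of 45 | C[C@H]1CC[C@@H]2OC(C)(C)CCC[C@@]2(C)[C@]1(O)CC/C=C/[C@]1(C)C[C@@]2(OCc3ccccc3)CC[C@@H]1C(C)(C)[C@@H]2Cc1cc(OS(=O)(=O)O)ccc1OCc1ccccc1 | intermediate
47 | CNP0255133.1: benzoxepane (5aR,6S,7S,9aS), bicyclooctane (1S,2R,4S,5S) | C[C@H]1CC[C@@H]2OC(C)(C)CCC[C@@]2(C)[C@]1(O)CCCC[C@]1(C)C[C@@]2(O)CC[C@@H]1C(C)(C)[C@@H]2Cc1cc(OS(=O)(=O)O)ccc1O | target

## Step count and risks

Total: 31 steps. Longest linear sequence: 15 steps (steps 2–6, 11–16 and 28–31 from cyclohex-2-en-1-one). The branch from 2-methylcyclohexane-1,3-dione (steps 17–27, then 28–31) is equally long.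

**Step 5 (key step).**
- What may go wrong: poor discrimination between the two absolute senses, and difficult separation of the two endo diastereomers, because the menthyl group is remote from the carbon that forms the first bond. The endo preference may also erode with the α-methyl acceptor, and proton transfer from unreacted enone to the ester enolate may stop the sequence after the first addition.
- Fallback: from 9, run the annulation with tert-butyl methacrylate to give the racemic tert-butyl keto ester F1. Cleave it with CF3CO2H to the keto acid F2. Resolve the acid by crystallising its 1-phenylethylammonium salt F3 (the amine enantiomer that crystallises with the required acid is chosen by trial) and liberate the (1R,2R,4S) acid F2. Yamaguchi esterification with 1 (2,4,6-trichlorobenzoyl chloride, Et3N, then DMAP) returns to the route at 12.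

**Step 11.**
- What may go wrong: slow or failed addition to a ketone flanked by two quaternary carbons; competing attack of the benzylic reagent through its ring (ortho attack) or on the ester.
- Fallback: from 16, make the exocyclic alkene first by Takai–Lombardo methylenation (CH2Br2, Zn, TiCl4), which gives the methylidene compound F4. Attach the arene by a Heck reaction (Pd(OAc)2, P(o-tol)3, Et3N, DMF, 100 °C) with 1-(benzyloxy)-2-iodo-4-(methoxymethoxy)benzene F6. F6 comes from 4-(methoxymethoxy)phenol by ortho-iodination to 2-iodo-4-(methoxymethoxy)phenol F5, then benzylation. Both allylic positions of F4 are quaternary, so β-hydride elimination can only give the styrene; the sequence returns at 24 and bypasses 23.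

**Step 14.**
- What may go wrong: insufficient face control or no turnover, if the hydroxymethyl group cannot hold iridium over the very congested trisubstituted alkene. Hydrogen would then arrive from the open face and give the C5 epimer.
- Fallback: from 25, change from substrate direction to catalyst control. An iridium phosphine–oxazoline catalyst of the [Ir(cod)(PHOX)]BArF type, with the ligand enantiomer matched to the required face, would hydrogenate the alkene after O-silylation of the alcohol and return at 26 after desilylation. No new skeleton is made.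

**Step 21.**
- What may go wrong: loss of a proton from the tertiary cation to give alkenes, slow seven-membered closure, or intermolecular etherification.
- Fallback: from 32, carry out the cross-metathesis with methyl vinyl ketone to the enone F7 and hydrogenate it to the hydroxy ketone F8. Close the ring as the cyclic O,S-ketal F9 (EtSH, Zn(OTf)2), oxidise to the sulfone F10 (mCPBA), and replace the sulfonyl group by methyl with AlMe3. This irreversible sequence through an oxocarbenium ion returns at 36.

**Step 28.**
- What may go wrong: low conversion of the neopentyl vinyl group of 28, while 43 is consumed by homodimerisation.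
- Fallback: replace metathesis by carbonyl olefination. From 42, open the epoxide with vinylmagnesium bromide and CuBr·SMe2 to the allyl carbinol F11. Hydroboration–oxidation (9-BBN; H2O2, NaOH) gives the diol F12. A Mitsunobu reaction with 1-phenyl-1H-tetrazole-5-thiol gives the sulfide F13, and oxidation (H2O2, ammonium molybdate) gives the sulfone F14. Julia–Kocienski olefination of F14 (KHMDS, 2.2 equiv) with aldehyde 27 returns at 44.

## Further compounds

F1 | step 5 | tert-butyl 4-(benzyloxy)-2-methyl-5-oxobicyclo[2.2.2]octane-2-carboxylate (racemic; relative configuration shown) | CC(C)(C)OC(=O)[C@]1(C)C[C@@]2(OCc3ccccc3)CC[C@@H]1CC2=O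
F2 | step 5 | (1R,2R,4S)-4-(benzyloxy)-2-methyl-5-oxobicyclo[2.2.2]octane-2-carboxylic acid (racemic from F1, then resolved) | OC(=O)[C@]1(C)C[C@@]2(OCc3ccccc3)CC[C@@H]1CC2=O
F3 | step 5 | 1-phenylethylammonium salt of F2 (amine stereochemistry not shown) | CC([NH3+])c1ccccc1.[O-]C(=O)[C@]1(C)C[C@@]2(OCc3ccccc3)CC[C@@H]1CC2=O
F4 | step 11 | (1R,2S,5R)-menthyl (1R,2R,4S)-4-(benzyloxy)-2,6,6-trimethyl-5-methylidenebicyclo[2.2.2]octane-2-carboxylate | CC(C)[C@@H]1CC[C@@H](C)C[C@H]1OC(=O)[C@]2(C)C[C@@]3(OCc4ccccc4)CC[C@@H]2C(C)(C)C3=C
F5 | step 11 | 2-iodo-4-(methoxymethoxy)phenol | COCOc1ccc(O)c(I)c1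
F6 | step 11 | 1-(benzyloxy)-2-iodo-4-(methoxymethoxy)benzene | COCOc1ccc(OCc2ccccc2)c(I)c1
F0 | step 14 | none | none
F7 | step 21 | (1S,2R,3S)-3-hydroxy-2-methyl-2-[(2E)-4-oxopent-2-en-1-yl]cyclohexyl acetate | CC(=O)O[C@H]1CCC[C@H](O)[C@@]1(C)C/C=C/C(C)=O
F8 | step 21 | (1S,2R,3S)-3-hydroxy-2-methyl-2-(4-oxopentyl)cyclohexyl acetate | CC(=O)O[C@H]1CCC[C@H](O)[C@@]1(C)CCCC(C)=O
F9 | step 21 | (5aS,6S,9aS)-2-(ethylsulfanyl)-2,5a-dimethyldecahydro-1-benzoxepin-6-yl acetate (mixture at C2) | CC(=O)O[C@H]1CCC[C@@H]2OC(C)(SCC)CCC[C@@]12C
F10 | step 21 | (5aS,6S,9aS)-2-(ethylsulfonyl)-2,5a-dimethyldecahydro-1-benzoxepin-6-yl acetate (mixture at C2) | CC(=O)O[C@H]1CCC[C@@H]2OC(C)(S(=O)(=O)CC)CCC[C@@]12C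
F11 | step 28 | (5aR,6S,7S,9aS)-2,2,5a,7-tetramethyl-6-(prop-2-en-1-yl)decahydro-1-benzoxepin-6-ol | C[C@H]1CC[C@@H]2OC(C)(C)CCC[C@@]2(C)[C@]1(O)CC=C
F12 | step 28 | (5aR,6S,7S,9aS)-6-(3-hydroxypropyl)-2,2,5a,7-tetramethyldecahydro-1-benzoxepin-6-ol | C[C@H]1CC[C@@H]2OC(C)(C)CCC[C@@]2(C)[C@]1(O)CCCO
F13 | step 28 | (5aR,6S,7S,9aS)-2,2,5a,7-tetramethyl-6-{3-[(1-phenyl-1H-tetrazol-5-yl)sulfanyl]propyl}decahydro-1-benzoxepin-6-ol | C[C@H]1CC[C@@H]2OC(C)(C)CCC[C@@]2(C)[C@]1(O)CCCSc1nnnn1-c1ccccc1
F14 | step 28 | (5aR,6S,7S,9aS)-2,2,5a,7-tetramethyl-6-{3-[(1-phenyl-1H-tetrazol-5-yl)sulfonyl]propyl}decahydro-1-benzoxepin-6-ol | C[C@H]1CC[C@@H]2OC(C)(C)CCC[C@@]2(C)[C@]1(O)CCCS(=O)(=O)c1nnnn1-c1ccccc1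
A1 | alternative 1 | protected full skeleton, product of the radical closure | C[C@H]1CC[C@@H]2OC(C)(C)CCC[C@@]2(C)[C@]1(O)CCCC[C@]1(C)C[C@@]2(O)CC[C@@H]1C(C)(C)[C@@H]2Cc1cc(OCc2ccc(OC)cc2)ccc1OCc1ccccc1
A2 | alternative 1 | seco keto oxepene, precursor of A1 | C[C@@H](CC[C@@H]1OC(C)(C)CCC=C1C)C(=O)CCCC[C@]1(C)C[C@@]2(O)CC[C@@H]1C(C)(C)[C@@H]2Cc1cc(OCc2ccc(OC)cc2)ccc1OCc1ccccc1
A3 | alternative 2 | bridgehead ketol, product of the bridging aldol | C=CC[C@]1(C)C[C@@]2(O)CC(=O)[C@@H]1C(C)(C)[C@@H]2Cc1cc(OCc2ccc(OC)cc2)ccc1OCc1ccccc1
A4 | alternative 2 | 4-acetylcyclohexanone, precursor of A3 | C=CC[C@]1(C)CC(=O)[C@@H](Cc2cc(OCc3ccc(OC)cc3)ccc2OCc2ccccc2)C(C)(C)[C@H]1C(C)=O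
A5 | alternative 3 | arylmethyl bicyclo[2.2.2]octan-1-ol, product of the ketyl closure | CC(C)(C)[Si](C)(C)OCCC[C@]1(C)C[C@@]2(O)CC[C@@H]1C(C)(C)[C@@H]2Cc1cc(OCc2ccc(OC)cc2)ccc1OCc1ccccc1
A6 | alternative 3 | styrenyl cyclohexanone, precursor of A5 | CC(C)(C)[Si](C)(C)OCCC[C@]1(C)CC(=O)CC[C@@H]1C(C)(C)/C=C/c1cc(OCc2ccc(OC)cc2)ccc1OCc1ccccc1
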